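The question is how much of what each flask has turned into product is still target when the batch ends.

common to all: starting material 1.8 M; free catalyst 180 mM; time 2.5 min

| charge | temperature |
|---|---|
| south-west | 55 °C |
| north | 15 °C |
| north-west | 35 °C |

    free catalyst + other conformer → free catalyst + isomer of the product A (k1 = 2.2 /M/s, Ea1 = 39.0 kJ/mol)
    starting material + free catalyst → spent catalyst (k2 = 0.0033 /M/s, Ea2 = 78.0 kJ/mol)
    target → over-reaction product (k3 = 0.019 /s, Ea3 = 87.0 kJ/mol)
    starting material ⇌ other conformer (K4 = 2.2, k4 = 0.025 /s, Ea4 = 74.0 kJ/mol, ΔH4 = −40.0 kJ/mol)
    starting material + free catalyst → free catalyst + target (k5 = 1.3 /M/s, Ea5 = 60.0 kJ/mol)
    target ⇌ isomer of the product B (K6 = 0.46, k6 = 0.037 /s, Ea6 = 93.0 kJ/mol, ΔH6 = −15.0 kJ/mol)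
    (constants at 35 °C)

- all constants are for 35 °C and move with temperature by the activation energies and enthalpies
- in a conversion other conformer counts as not yet reacted

- which flask leads in share of target in all that became target or isomer of the product A or over-reaction product or isomer of the product B ("all alike" within 1.5 percentage points) (south-west / north / north-west / all alike)
- share of target in all that became target or isomer of the product A or over-reaction product or isomer of the product B, south-west
- share of target in all that became target or isomer of the product A or over-reaction product or isomer of the product B, north
- share of target in all that became target or isomer of the product A or over-reaction product or isomer of the product B, north-west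

Two chemists dispute this. The first holds that the share is made at the first fork. A molecule of starting material, with free catalyst taken at its charge, goes to target at rate 0.234 /s or to other conformer at 0.025 /s, and he counts the conformer as lost to isomer of the product A. The chance of target, φ, is then 90.3 % at 35 °C and 93.2 % at 15 °C. For him target then stays as it is, so the shares stand near these figures.

The second chemist, whose reckoning is mine, follows the molecule past the fork. In the north-west flask, target and isomer of the product B exchange at a relaxation rate of 0.117 /s, faster than over-reaction at 0.019 /s. The pair therefore acts as one balanced pool. With K the equilibrium constant of that exchange, here 0.46, the fraction present as target is one over one plus K.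

The leak constant k_L is the over-reaction constant times that fraction, the first-order rate at which the pool drains: 0.0130 /s. Over the batch time t the survival is S = exp(−k_L t), here 0.142, so the north-west share, φS over one plus K, is 8.80 %.

In the south-west flask, k_L t is 17.1, so its share rounds to zero. In the north flask, K is 0.691 and k_L is 0.00106 /s, which gives 47.0 %. That figure is the weak one, because the north relaxation rate of 0.00729 /s means a relaxation time of 137 s, less than the batch of 150 s but not by much. So I do not count on the north pool balancing within the batch, and I expect my number to come out low.

The forecast takes the survival side. It names north as leader, with 0 % south-west (up to 0.01 %), 56 % north (52 % to 60 %) and 9.2 % north-west (7.5 % to 11 %), on the ground that “the result depends mainly on how much target survives”. Its north value stands above mine.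

The simulation gives 0 % south-west, 56.0 % north and 9.14 % north-west, so north leads and the forecast holds. The largest single effect is what temperature does to over-reaction: without it, the south-west-minus-north gap shrinks from 56 percentage points to 1.4 points. The first chemist's view fits isomer of the product A: north-west it stands at 9.48 % at the end and 9.48 % at 25.0 min, against the 9.70 % of his fork. From 1.25 min to the end, k_L predicts that 37.7 % of north-west target remains, and the flask goes from 23.0 % to 9.12 %. Run at 30 °C, the south-west flask has k_L 0.00720 /s, which with φ kept at its north-west value gives 20.4 %, and its share of target is 19.9 %.

Its constants were chosen freely; the result is computed.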